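I was asked what the cedar flask held at 40 min and whether any step from there adds first product, so I reckoned with the rate of loss.

| flask | substrate | gas | temperature | remark | time |
|---|---|---|---|---|---|
| cedar | 2.3 M | 200 mM (held) | 70 °C | the very flask that is asked about, followed so far |  |
| alder | 1.5 M | 200 mM (held) | 55 °C | run made earlier |  |
| flask | 2.3 M | 200 mM (held) | 70 °C |  | 40 min |

- cedar (time / min: first product / %): 6.00: 85.8; 12.0: 69.8; 15.0: 63.5; 25.0: 43.9; 30.0: 37.5; 40.0: 25.8
- alder (time / min: first product / %): 2.00: 48.5; 5.00: 79.8; 6.00: 84.5; 10.0: 87.4; 12.0: 86.7; 15.0: 84.4

(each reading ± 0.5 percentage points)

- east: change nothing and wait 12 min more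
- south-east: at 40 min take out 90% of the first product then present, then wait 12 min
- north: at 40 min raise the temperature by 15 K, then wait 12 min

- at the start none of reagent is dissolved
- first product that was removed still counts
- reactions considered so far: reagent + first product -> double product + released group; reagent + double product -> tris adduct + released group; gas <-> reagent; reagent + tris adduct -> tetra adduct + released group; substrate + reagent -> first product + released group

- first product, in percent of the substrate first charged, at 40 min
- which option adds most first product ("none" when 2 percentage points or less is all one gets) (east / south-east / north / none)
- first product present, with what was taken out counted in, in percent of the substrate first charged, after east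
- first product present, with what was taken out counted in, in percent of the substrate first charged, after north

The cedar flask lost 16 percentage points of first product in the 6.00 min after 6.00 min, but 12 points in the 10.0 min after 30.0 min. The rate per minute had thus slowed by a factor of 2.28, while first product in those windows fell by a factor of 2.46, so I read the falling first product as the brake. I named the loss constant, the pseudo-first-order fall of ln(first product) per minute between 12.0 min and 40.0 min, 0.0355 min⁻¹.

For now I took the cedar reading of 25.8%, with its scatter of 0.5 points. A further 12 min slows the rate by a factor of 1.53, so east gave me 16.8%. South-east exposes 10.0% of the first product to this loss, which costs 0.9 points. The alder run, colder but also charged with less substrate, fell more slowly, at 0.00699 min⁻¹ net between 10.0 min and 15.0 min, so I guessed north to lie below east, without a figure of my own. No cedar reading after 6.00 min rose, so I answered none.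

The forecast stood at 25.9%, 17% after east, 9% after north and none: “No option adds first product, because no substrate is left to feed it”. The simulation gave 25.9%, 16.8% after east, 9.57% after north and none, with south-east at −0.92 points.

    reagent + first product → double product + released group (k = 0.00309 M⁻¹ s⁻¹, Ea = 58.0 kJ mol⁻¹)
    reagent + double product → tris adduct + released group (k = 0.0838 M⁻¹ s⁻¹, Ea = 59.0 kJ mol⁻¹)
    gas ⇌ reagent, rate k3*(csat - [reagent]) (kL = 0.227 s⁻¹)
    reagent + tris adduct → tetra adduct + released group (k = 0.00274 M⁻¹ s⁻¹, Ea = 63.0 kJ mol⁻¹)
    substrate + reagent → first product + released group (k = 0.0760 M⁻¹ s⁻¹, Ea = 50.0 kJ mol⁻¹)
    (constants at 70 °C)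

The cedar flask had not come to rest at 40 min, when it held 25.9% first product, 38.0% tris adduct and 35.1% tetra adduct. The loss constant divides first product by 3.61 × 10⁵ between then and 400 min, and the computed run ends there with 0% first product and >99.9% tetra adduct.

For the neighbour with 1.4 M of substrate, I carried the loss constant over unchanged and counted the whole charge as first product from the start, which gave 24.2% at 40 min. The computed value is 25.0%.

The numbers in the tables stem from a simulated flask with made-up constants; the scatter is artificial.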